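Readings and results are simulated with constants of no real substance, and the scatter is random.

74.1 % of the partner charged stood as product at the last reading of zeta, at a partner-to-substrate charge ratio of 0.675, and 54.7 % at the last reading of theta, at 1.50, taking partner as used up in both.

| flask | substrate | partner | temperature | remark | time |
|---|---|---|---|---|---|
| zeta | 0.80 M | 0.54 M | 29 °C | run made earlier |  |
| theta | 0.80 M | 1.2 M | 37 °C | run made earlier |  |
| eta | 1.6 M | 0.80 M | 29 °C | run made earlier |  |
| elm | 0.80 M | 0.800 M | 40 °C |  | 3.0 h |
| maple | 0.80 M | 0.800 M | 25 °C |  | 3.0 h |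

- zeta (time / h: product / %, substrate / %): 0.417: 25, 73; 0.833: 33, 66; 1.50: 43, 58; 3.00: 46, 51; 6.00: 50, 51
- theta (time / h: product / %, substrate / %): 0.333: 55, 43; 0.833: 74, 29; 1.50: 77, 21; 2.50: 80, 22; 4.00: 82, 19
- eta (time / h: product / %, substrate / %): 0.500: 32, 68; 1.33: 36, 66; 2.50: 41, 59; 4.00: 42, 56; 6.00: 42, 54

(each reading ± 1.5 percentage points)

- percent here means substrate units held: one homo dimer A counts as two
- what is said of product includes crystals
- crystals is a solid; its amount is given per volume of the solution
- steps thought possible: substrate + partner -> product; 2 substrate -> homo dimer A; 2 partner -> homo dimer B; crystals <-> product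

- the best flask by amount of product, in percent of the substrate charged; "all alike" if 1.5 percentage points covers them all (elm / maple / all alike)
- amount of product at the end, in percent of the substrate charged, elm
- amount of product at the end, in percent of the substrate charged, maple

Go to logarithms: between those two runs, which also differ in temperature (29 °C against 37 °C), the yield as read falls 0.380 decades per decade of ratio. Carry it to the ratio of 1.00 in elm and maple, and my own reckoning gives 63.8 %: this is the partner yield, product formed per partner used, a selectivity for the partner. With the two charges equal, read that figure as the product percentage, in percent of the substrate charged, once partner is used.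

The forecast, reckoned its own way, says 65 % for elm, 63 % for maple, and all alike: “The two flasks are essentially alike, though this is uncertain.”

The flasks give 62.5 % in elm and 62.8 % in maple, a gap of 0.30 percentage points, smaller than the margin, so all alike stands.

    substrate + partner → product, rate k1*[substrate]*[partner]^1.5 (k = 6.40 × 10⁻⁴ L¹·⁵ mol⁻¹·⁵ s⁻¹, Ea = 42.0 kJ mol⁻¹)
    2 substrate → homo dimer A (k = 2.70 × 10⁻⁷ L mol⁻¹ s⁻¹, Ea = 88.0 kJ mol⁻¹)
    2 partner → homo dimer B (k = 1.00 × 10⁻⁴ L mol⁻¹ s⁻¹, Ea = 64.0 kJ mol⁻¹)
    crystals ⇌ product, rate k4*(cs4 - [product]) while solid is left; crystals form when [product] > cs4 (solubility = 0.540 M, k = 0.00130 s⁻¹)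
    (constants at 25 °C)

At 3.00 h elm has 4.7 % of its partner left and maple 14 %, so elm has used more, yet its yield per partner used is 65.5 % against 72.7 % in maple. Now read maple at 12 h, with 3.1 % of its partner left: 63.8 % of the partner used reckons to 61.8 %. Maple at that time holds 70.9 % product, crystals counted in, a yield per partner used of 73.2 %.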